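# Proposed synthesis of 2,3-dehydrosilychristin by dearomative 1,2-boronate migration

Locants: the dihydrobenzofuran is numbered O1, C2, C3, C3a, C4–C7, C7a (ring B is its benzo ring, ring D its dihydrofuran ring, ring E the aryl group on C2). Flavonoid locants are used for ring A (phloroglucinol ring) and ring C (pyranone).

## The problem

2,3-Dehydrosilychristin (25) joins a flat 3,5,7-trihydroxychromen-4-one (rings A and C) through its C2 to C5 of a 2,3-dihydrobenzofuran (rings B and D). Ring D carries a 4-hydroxy-3-methoxyphenyl group (ring E) on C2 and a hydroxymethyl group on C3. The only stereocentres are C2 (R) and C3 (S) of ring D, with aryl and hydroxymethyl trans. The rest of the molecule is achiral, so the absolute configuration must come from a catalyst or reagent, whereas the relative configuration can be relayed from one centre to the other and is also the thermodynamically preferred one. C2 is a benzylic ether carbon para to an oxygen of ring E. Strong acid, or base once the ring E phenol is free, can therefore open the C2–O1 bond through a benzylic cation or a quinone methide, and a carbonyl group on C3 invites epimerisation and β-elimination of the ring B phenoxide. Six hydroxyl groups must be kept apart from the single methoxy group, which excludes methyl ethers as phenol protection, and the free flavonol is oxidised by air in base, so the phenols should be unmasked last and under neutral conditions. Rings A and C are standard chemistry from a phloroglucinol ketone and an aryl aldehyde. The real task is ring D with its two stereocentres, on a ring B that bears an oxygen on C7 and a one-carbon handle on C5. The enabling feature is that O1–C2–C3 of ring D is the reduced form of the enol-ether C2=C3 bond of an aromatic benzofuran. An aryl group on C2 and a carbon branch on C3 on opposite faces is the pattern left by anti addition of a migrating aryl group and a carbon electrophile across that bond, and C2–H is the most acidic proton of a benzofuran, so boron can be placed exactly there.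

## Retrosynthesis

**Protecting groups (25 ⇒ 24).** The last operation is the cleavage of the four benzyl–oxygen bonds of 24. Benzyl ethers are preferred to silyl ethers, which would not survive the hydroxide and peroxide used to build the flavonol. They are preferred to acetal-type groups because acidic removal endangers the C2–O1 bond once ring E is a free phenol. The forward step must cleave aryl benzyl ethers faster than the benzylic C2–O1 bond and leave the chromone double bond alone.

**Flavonol (24 ⇒ 23 ⇒ 20 + 22).** In 24 the O1–C2 bond of ring C and the C3–OH bond are cut together, giving the 2'-hydroxychalcone 23. Chalcone 23 is cut at its Cα=Cβ bond into aldehyde 20 and ketone 22, and 22 is the dibenzyl ether of commercial 21. This is preferred to an aroyl-transfer and cyclodehydration sequence, which needs the acid oxidation level on ring B and a ketone already oxygenated at its methyl carbon. It is preferred to building ring A last (Alternative 1) because 21 brings ring A ready-made. Aldehyde 20 holds all the stereochemistry and nothing of the flavonol. The condensation is safe for ring D because 20 has no acidifying group on C3. The oxidative cyclisation must close the six-membered ring and not the five-membered aurone ring, although 23 has a 6'-benzyloxy group.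

**One-carbon branch (20 ⇒ 19 ⇒ 17 ⇒ 16).** The aldehyde of 20 is masked as the dioxolane of 19. The hydroxymethyl carbon of 19 is recognised as the first carbon of an allyl group: the C=C bond of the propenyl compound 17 is cut, and 17 is the double-bond isomer of the allyl compound 16. Two of the three allyl carbons are discarded, but allyl is the carbon electrophile for which the key step has a close enantioselective model, and a direct one-carbon electrophile has none. In the forward direction the double bond must move by one position only, since a second shift would reach C3 and destroy the stereocentre. The cleavage must be followed at once by reduction, because aldehyde 18 is an α-aryl aldehyde β to the ring oxygen.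

**Boron (16 ⇒ 15).** The C2–H bond of 16 is traced back to the C2–B bond of 15. The forward reaction must replace boron by hydrogen with retention, so that the aryl group stays trans to the C3 branch.

**Key disconnection (15 ⇒ 8 + 11 + 12).** In 15 the C2–aryl bond and the C3–CH2 bond are cut at once, leaving the aromatic benzofuran 8, the aryl boronate 11 and allyl acetate 12. In the forward sense 8 is lithiated at C2 (13), 13 and 11 combine to the boronate complex 14, and 14 is allylated at C3 while the aryl group moves from boron to C2. The neighbouring cuts are C2–C3 alone (Alternative 2) or C2–C3 together with O1–C2 (Alternative 3). Both lead to open-chain precursors in which ring E is attached early and over several steps. Here all three precursors are flat, achiral and quickly made, and one step forms two C–C bonds and both stereocentres. The forward reaction must attack at C3 rather than transfer a group from boron to the metal, must migrate anti (trans product), and must select one face through a chiral ligand.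

**Benzofuran (8 ⇒ 7 ⇒ 5 ⇒ 3 + 4 ⇒ 2 ⇒ 1).** The acetal of 8 is removed to give 7. The O1–C2 bond of 7 is cut (addition of the phenol of 6 to its alkyne), and the C3a–C3 bond is cut as a Sonogashira coupling of iodophenol 3 with alkyne 4 to give 5. Iodophenol 3 differs from commercial 1 only in carrying benzyl instead of methyl on the oxygen that becomes O7, which leads through catechol 2. The iodine of 1 already marks C3a, which speaks against O-alkylation and cyclodehydration routes that have to find that position. The one demanding step is benzylation of 2 at the oxygen meta to the formyl group.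

**Side fragments (11 ⇒ 10 ⇒ 9).** The C–B bond of 11 is cut to bromide 10, and the O-benzyl bond of 10 to commercial 9.

## Roads not taken

**Alternative 1:** Ring A is built last by Danheiser benzannulation, cutting C5–C6, C7–C8 and C4a–C5.
- **Forward key step:** the pyranonyl diazomethyl ketone A2 is irradiated with the silyloxyalkyne A3. Wolff rearrangement gives a vinylketene, [2+2] addition of A3 a cyclobutenone, and four-electron opening followed by six-electron closure the phenol A1.
- **Merits:** ring A arrives with O5 free and O7 silylated, the C3 oxygen is already in place as a benzyl ether, and no chalcone has to be cyclised oxidatively, so the aurone problem does not arise. In this respect the road is better than the chosen one.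
- **Weak points:**
  - It leaves the real problem untouched: A2 already contains ring D with both stereocentres and would have to take them from another plan.
  - A2 needs a 2-aryl-3-alkoxypyranone-6-carboxylic acid and its conversion into a diazoketone, which is longer than steps 13–15 that add rings A and C from commercial 21.
  - The vinyl arm of the ketene is the C5=C6 bond of a cross-conjugated pyranone, a demanding case for the electrocyclic closure.
  - A photochemical step on a late, strongly absorbing intermediate puts the most valuable material at risk.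
- **Comparison:** the chosen plan sets against the cleaner ring A chemistry the fact that ring A is bought, and that its own uncertain step 15 has a known two-step substitute.

**Alternative 2:** Ring D is closed at the C2–C3 bond by carbenoid C–H insertion.
- **Forward key step:** the aryldiazoacetate A5 is treated with Rh2(S-DOSP)4, dirhodium tetrakis[N-(dodecylbenzenesulfonyl)prolinate], a dimer of divalent rhodium, or its enantiomer. The carbenoid inserts into a benzylic C–H bond of the neighbouring aryl-methyl ether and gives the ester A4.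
- **Merits:** this is the road closest to established chemistry. It is catalytic in chirality, and the C3 branch arrives as an ester, one reduction from hydroxymethyl, where the chosen plan spends steps 9–11.
- **Weak points:**
  - Insertion into a methylene C–H bond next to an electron-rich arene has catalyst-dependent diastereo- and enantioselectivity. The kinetic product is often the cis ester, and its epimerisation through the C3 enolate can open ring D by β-elimination.
  - The carbenoid can also attack ring E or the ether oxygen.
  - A5 needs a linear sequence with ring E attached at the start (etherification, acetate side chain, diazo transfer).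
  - The C5 bromide must later become the aldehyde, which forces reduction and protection of the ester first.
- **Comparison:** on precedent and on the oxidation level of the C3 branch this road is better, and it is kept as the fallback for step 8. The chosen plan sets against it convergence (three simple pieces joined in the step that forms both C–C bonds) and a trans selectivity built into the mechanism.

**Alternative 3:** Both bonds to C2 of ring D, C2–C3 and O1–C2, are formed in a [4+1] annulation.
- **Forward key step:** Cs2CO3 eliminates sulfinate from sulfone A7 to give the ortho-quinone methide A9 and deprotonates the chiral sulfonium salt A8. The ylide carbon adds to the methide carbon, and the phenoxide displaces the sulfide to give A6.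
- **Merits:** the annulation is convergent and runs under mild base. The C3 branch arrives at the hydroxymethyl oxidation level, the trans relation follows from the anti betaine and SN2 closure, and no boron has to be removed. In these respects it is better than the chosen plan.
- **Weak points:**
  - Enantiocontrol would rest on a stoichiometric chiral sulfide in the addition of a semi-stabilised benzylic ylide to a transient quinone methide, for which reliable induction is not established.
  - A9 carries a hydrogen-bearing carbon on its methide terminus and can tautomerise to a vinylphenol or lose silanolate.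
  - An electron-rich benzylic ylide is prone to [2,3]-sigmatropic rearrangement.
  - A7 is a multistep target in itself.
- **Comparison:** the step is as unproven in its asymmetric form as step 8. The chosen plan sets against the better oxidation level catalytic chirality, one stable boronate complex in place of two short-lived intermediates, and a ring D C–O bond taken ready-made from a benzofuran.

Key step: step 8

Assumption: step 8 is written for the enantiomer of BINAP that proves to deliver (2R,3R)-15.

## Route

Step 1
Reactants: 1 5-iodovanillin (4-hydroxy-3-iodo-5-methoxybenzaldehyde)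
Product: 2 3,4-dihydroxy-5-iodobenzaldehyde
Conditions: AlCl3 (1.2 equiv), pyridine (4.5 equiv), CH2Cl2, reflux; then aqueous HCl
Reagents that add atoms: none
Why: Lewis-acid demethylation of an ortho-hydroxy aryl methyl ether: AlCl3 is held between the phenoxide and the methoxy oxygen and chloride removes the methyl group; aldehyde and aryl iodide are not affected.

Step 2
Reactants: 2 3,4-dihydroxy-5-iodobenzaldehyde
Product: 3 3-benzyloxy-4-hydroxy-5-iodobenzaldehyde
Conditions: NaH (2.2 equiv), DMSO, rt; BnBr (1.0 equiv), rt; then aqueous HCl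
Reagents that add atoms: benzyl bromide, BrCc1ccccc1
Why: Williamson etherification of the catechol dianion: the 4-oxide is delocalised into the para formyl group and flanked by iodine, so the more basic 3-oxide should take the single equivalent of benzyl bromide.

Step 3
Reactants: 3 3-benzyloxy-4-hydroxy-5-iodobenzaldehyde; 4 ethynyltrimethylsilane
Product: 5 3-benzyloxy-4-hydroxy-5-[(trimethylsilyl)ethynyl]benzaldehyde
Conditions: Pd(PPh3)2Cl2 (2 mol%), CuI (4 mol%), Et3N, THF, rt
Reagents that add atoms: none
Why: Sonogashira coupling; the electron-poor aryl iodide adds to zerovalent palladium at room temperature and free ortho-iodophenols are tolerated.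

Step 4
Reactants: 5 3-benzyloxy-4-hydroxy-5-[(trimethylsilyl)ethynyl]benzaldehyde
Product: 7 7-benzyloxy-1-benzofuran-5-carbaldehyde, via ethynylphenol 6 (not isolated)
Conditions: TBAF (1 M in THF, 2.5 equiv), THF, 65 °C
Reagents that add atoms: none
Why: Fluoride removes the silyl group and the phenoxide of 6 adds 5-endo-dig to the terminal alkyne, closing the furan ring (base-mediated cycloisomerisation of an ortho-ethynylphenol).

Step 5
Reactants: 7 7-benzyloxy-1-benzofuran-5-carbaldehyde
Product: 8 7-benzyloxy-5-(1,3-dioxolan-2-yl)-1-benzofuran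
Conditions: ethylene glycol (5 equiv), PPTS (5 mol%), toluene, reflux, Dean–Stark trap
Reagents that add atoms: ethylene glycol, OCCO
Why: Acid-catalysed acetalisation with azeotropic removal of water; the dioxolane shields the aldehyde from n-BuLi in step 8 and NaBH4 in step 11, and the weak acid spares the benzofuran.

Step 6
Reactants: 9 4-bromo-2-methoxyphenol
Product: 10 1-benzyloxy-4-bromo-2-methoxybenzene
Conditions: BnBr (1.1 equiv), K2CO3 (1.5 equiv), DMF, rt
Reagents that add atoms: benzyl bromide, BrCc1ccccc1
Why: Williamson etherification of a phenol.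

Step 7
Reactants: 10 1-benzyloxy-4-bromo-2-methoxybenzene
Product: 11 2-(4-benzyloxy-3-methoxyphenyl)-4,4,5,5-tetramethyl-1,3,2-dioxaborolane
Conditions: bis(pinacolato)diboron (1.1 equiv), Pd(dppf)Cl2 (3 mol%), KOAc (3 equiv), 1,4-dioxane, 85 °C
Reagents that add atoms: bis(pinacolato)diboron, CC1(C)OB(OC1(C)C)B1OC(C)(C)C(C)(C)O1
Why: Miyaura borylation of an aryl bromide; the weak acetate base prevents further coupling of the product.

Step 8
Reactants: 8 7-benzyloxy-5-(1,3-dioxolan-2-yl)-1-benzofuran; 11 2-(4-benzyloxy-3-methoxyphenyl)-4,4,5,5-tetramethyl-1,3,2-dioxaborolane; 12 allyl acetate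
Product: 15 (2R,3R)-3-allyl-7-benzyloxy-2-(4-benzyloxy-3-methoxyphenyl)-5-(1,3-dioxolan-2-yl)-2-(4,4,5,5-tetramethyl-1,3,2-dioxaborolan-2-yl)-2,3-dihydro-1-benzofuran, via 2-lithiobenzofuran 13 (not isolated), via lithium boronate complex 14 (not isolated)
Conditions: n-BuLi (1.05 equiv), THF, −78 °C; 11 (1.0 equiv), −78 °C to rt; then Pd2(dba)3 (2.5 mol%), BINAP (6 mol%, enantiomer chosen for the drawn configuration of 15), 12 (1.2 equiv), THF, rt
Reagents that add atoms: none
Why: Proposed new method: n-BuLi removes the most acidic proton of 8 (C2–H) to give 13, which adds to the boron of 11 to form the tetracoordinate boronate 14; oxidative addition of 12 to zerovalent palladium gives a cationic π-allyl complex of divalent palladium, which is attacked from outside by C3 of the electron-rich C2=C3 bond of 14 while the aryl group shifts from boron to C2, where positive charge builds up next to O1. The closest known reaction type is the same palladium/BINAP-catalysed allylation with 1,2-migration of indol-2-yl boronate complexes, which gives trans-2,3-disubstituted 2-borylindolines, together with halogen-induced 1,2-migrations of benzofuran-2-yl boronate complexes that also begin with attack of the electrophile at C3. No ring is closed; two C–C bonds (C3–CH2 and C2–aryl) are formed and the furan ring loses its aromaticity. The configuration at C3 is set by the chiral bisphosphine on the π-allyl electrophile, which selects the face of the benzofuran; the configuration at C2 follows from it, because the migrating aryl group must enter antiperiplanar to the new C3–allyl bond, so aryl and allyl come out trans and boron cis to allyl. The step needs attack at C3 in preference to transfer of an aryl or benzofuranyl group from boron to palladium (plain allyl–aryl coupling); the fully coordinated boron of 14, the high electron density at C3 (β-carbon of an enol ether whose α-carbon carries a borate) and the outer-sphere reactivity of the cationic allyl complex favour it. Only the ring E aryl group can migrate, since the benzofuranyl group is the nucleophile and the pinacol oxygens do not shift, and the dioxolane and benzyl ethers are inert to the reagents at these temperatures.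

Step 9
Reactants: 15 (2R,3R)-3-allyl-7-benzyloxy-2-(4-benzyloxy-3-methoxyphenyl)-5-(1,3-dioxolan-2-yl)-2-(4,4,5,5-tetramethyl-1,3,2-dioxaborolan-2-yl)-2,3-dihydro-1-benzofuran
Product: 16 (2R,3R)-3-allyl-7-benzyloxy-2-(4-benzyloxy-3-methoxyphenyl)-5-(1,3-dioxolan-2-yl)-2,3-dihydro-1-benzofuran
Conditions: TBAF·3H2O (3 equiv), toluene, 45 °C
Reagents that add atoms: none
Why: Fluoride-promoted protodeboronation of a tertiary benzylic pinacol boronate: fluoride adds to boron and water protonates the C–B bond from the front, with retention, so hydrogen takes the place of boron cis to the allyl group and the aryl group stays trans to it.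

Step 10
Reactants: 16 (2R,3R)-3-allyl-7-benzyloxy-2-(4-benzyloxy-3-methoxyphenyl)-5-(1,3-dioxolan-2-yl)-2,3-dihydro-1-benzofuran
Product: 17 (2R,3R)-7-benzyloxy-2-(4-benzyloxy-3-methoxyphenyl)-5-(1,3-dioxolan-2-yl)-3-[(E)-prop-1-enyl]-2,3-dihydro-1-benzofuran
Conditions: Pd(dba)2 (1 mol%), P(t-Bu)3 (1 mol%), isobutyryl chloride (1 mol%), toluene, 80 °C
Reagents that add atoms: none
Why: One-position alkene isomerisation by a bulky palladium hydride formed in situ from zerovalent palladium and the acid chloride: hydride addition to the terminal alkene and β-hydride elimination give the 2-alkene, and the hindered internal alkene next to the ring should react much more slowly, so the double bond stops short of C3; the alkene geometry is of no consequence.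

Step 11
Reactants: 17 (2R,3R)-7-benzyloxy-2-(4-benzyloxy-3-methoxyphenyl)-5-(1,3-dioxolan-2-yl)-3-[(E)-prop-1-enyl]-2,3-dihydro-1-benzofuran
Product: 19 [(2R,3S)-7-benzyloxy-2-(4-benzyloxy-3-methoxyphenyl)-5-(1,3-dioxolan-2-yl)-2,3-dihydro-1-benzofuran-3-yl]methanol, via 3-carbaldehyde 18 (not isolated)
Conditions: O3, CH2Cl2/MeOH 4:1, −78 °C, Sudan Red 7B as end-point indicator; then NaBH4 (4 equiv), −78 to 0 °C
Reagents that add atoms: ozone, [O-][O+]=O
Why: Ozonolysis with reductive work-up: the alkene reacts far faster with ozone than the alkoxyarenes and the dye marks the end point; NaBH4 reduces the peroxidic intermediate through aldehyde 18 to the alcohol in the cold, before the α-aryl aldehyde can epimerise or expel the ring oxygen. The change of the C3 descriptor from R to S reflects only the priority of the new CH2OH group.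

Step 12
Reactants: 19 [(2R,3S)-7-benzyloxy-2-(4-benzyloxy-3-methoxyphenyl)-5-(1,3-dioxolan-2-yl)-2,3-dihydro-1-benzofuran-3-yl]methanol
Product: 20 (2R,3S)-7-benzyloxy-2-(4-benzyloxy-3-methoxyphenyl)-3-(hydroxymethyl)-2,3-dihydro-1-benzofuran-5-carbaldehyde
Conditions: 1 M aqueous HCl, THF, rt
Reagents that add atoms: water, O
Why: Acid hydrolysis of an aryl dioxolane; dilute acid at room temperature should not ionise the C2–O1 bond while the ring E oxygen is benzylated.

Step 13
Reactants: 21 2',4',6'-trihydroxyacetophenone
Product: 22 1-[2,4-bis(benzyloxy)-6-hydroxyphenyl]ethanone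
Conditions: BnBr (2.1 equiv), K2CO3 (2.2 equiv), DMF, rt
Reagents that add atoms: benzyl bromide, BrCc1ccccc1
Why: Williamson etherification; one ortho hydroxyl is hydrogen-bonded to the ketone, is the least nucleophilic and stays free, as the later cyclisation requires.

Step 14
Reactants: 20 (2R,3S)-7-benzyloxy-2-(4-benzyloxy-3-methoxyphenyl)-3-(hydroxymethyl)-2,3-dihydro-1-benzofuran-5-carbaldehyde; 22 1-[2,4-bis(benzyloxy)-6-hydroxyphenyl]ethanone
Product: 23 (E)-1-[2,4-bis(benzyloxy)-6-hydroxyphenyl]-3-[(2R,3S)-7-benzyloxy-2-(4-benzyloxy-3-methoxyphenyl)-3-(hydroxymethyl)-2,3-dihydro-1-benzofuran-5-yl]prop-2-en-1-one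
Conditions: KOH (50% aq., 10 equiv), EtOH/THF 1:1, rt
Reagents that add atoms: none
Why: Claisen–Schmidt condensation of a methyl ketone enolate with a non-enolisable aryl aldehyde, giving the (E)-chalcone after loss of water; ring D has no acidic hydrogen under these conditions and the primary alcohol is a spectator.

Step 15
Reactants: 23 (E)-1-[2,4-bis(benzyloxy)-6-hydroxyphenyl]-3-[(2R,3S)-7-benzyloxy-2-(4-benzyloxy-3-methoxyphenyl)-3-(hydroxymethyl)-2,3-dihydro-1-benzofuran-5-yl]prop-2-en-1-one
Product: 24 5,7-bis(benzyloxy)-2-[(2R,3S)-7-benzyloxy-2-(4-benzyloxy-3-methoxyphenyl)-3-(hydroxymethyl)-2,3-dihydro-1-benzofuran-5-yl]-3-hydroxy-4H-chromen-4-one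
Conditions: H2O2 (30% aq., 5 equiv), NaOH (2 M aq.), MeOH/THF, 0 °C to rt
Reagents that add atoms: hydrogen peroxide, OO
Why: Algar–Flynn–Oyamada oxidation: hydroperoxide oxidises the enone, the 2'-phenoxide closes the six-membered ring at the β-carbon and excess peroxide dehydrogenates the dihydroflavonol; low temperature and the electron-rich β-aryl group favour the six-membered ring over the aurone.

Step 16
Reactants: 24 5,7-bis(benzyloxy)-2-[(2R,3S)-7-benzyloxy-2-(4-benzyloxy-3-methoxyphenyl)-3-(hydroxymethyl)-2,3-dihydro-1-benzofuran-5-yl]-3-hydroxy-4H-chromen-4-one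
Product: 25 2,3-dehydrosilychristin, 3,5,7-trihydroxy-2-[(2R,3S)-7-hydroxy-2-(4-hydroxy-3-methoxyphenyl)-3-(hydroxymethyl)-2,3-dihydro-1-benzofuran-5-yl]-4H-chromen-4-one
Conditions: H2 (1 atm), Pd/C (10% Pd), THF/MeOH 1:1, rt
Reagents that add atoms: none
Why: Hydrogenolysis of four aryl benzyl ethers under neutral conditions; these cleave faster than the hindered cyclic benzylic C2–O1 bond, and the chromone double bond is not reduced at atmospheric pressure.

## Compound list

1 | 5-iodovanillin (4-hydroxy-3-iodo-5-methoxybenzaldehyde) | COc1cc(C=O)cc(I)c1O | starting material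
2 | 3,4-dihydroxy-5-iodobenzaldehyde | O=Cc1cc(O)c(O)c(I)c1 | intermediate
3 | 3-benzyloxy-4-hydroxy-5-iodobenzaldehyde | O=Cc1cc(I)c(O)c(OCc2ccccc2)c1 | intermediate
4 | ethynyltrimethylsilane | C#C[Si](C)(C)C | starting material
5 | 3-benzyloxy-4-hydroxy-5-[(trimethylsilyl)ethynyl]benzaldehyde | O=Cc1cc(C#C[Si](C)(C)C)c(O)c(OCc2ccccc2)c1 | intermediate
6 | 3-benzyloxy-5-ethynyl-4-hydroxybenzaldehyde | O=Cc1cc(C#C)c(O)c(OCc2ccccc2)c1 | intermediate (not isolated)
7 | 7-benzyloxy-1-benzofuran-5-carbaldehyde | O=Cc1cc2ccoc2c(OCc2ccccc2)c1 | intermediate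
8 | 7-benzyloxy-5-(1,3-dioxolan-2-yl)-1-benzofuran | c1cc2cc(C3OCCO3)cc(OCc3ccccc3)c2o1 | intermediate
9 | 4-bromo-2-methoxyphenol | COc1cc(Br)ccc1O | starting material
10 | 1-benzyloxy-4-bromo-2-methoxybenzene | COc1cc(Br)ccc1OCc1ccccc1 | intermediate
11 | 2-(4-benzyloxy-3-methoxyphenyl)-4,4,5,5-tetramethyl-1,3,2-dioxaborolane | COc1cc(B2OC(C)(C)C(C)(C)O2)ccc1OCc1ccccc1 | intermediate
12 | allyl acetate | C=CCOC(C)=O | starting material
13 | [7-benzyloxy-5-(1,3-dioxolan-2-yl)-1-benzofuran-2-yl]lithium | [Li]c1cc2cc(C3OCCO3)cc(OCc3ccccc3)c2o1 | intermediate (not isolated)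
14 | lithium (4-benzyloxy-3-methoxyphenyl)[7-benzyloxy-5-(1,3-dioxolan-2-yl)-1-benzofuran-2-yl](pinacolato)borate | [Li+].COc1cc([B-]2(c3cc4cc(C5OCCO5)cc(OCc5ccccc5)c4o3)OC(C)(C)C(C)(C)O2)ccc1OCc1ccccc1 | intermediate (not isolated)
15 | (2R,3R)-3-allyl-7-benzyloxy-2-(4-benzyloxy-3-methoxyphenyl)-5-(1,3-dioxolan-2-yl)-2-(4,4,5,5-tetramethyl-1,3,2-dioxaborolan-2-yl)-2,3-dihydro-1-benzofuran (aryl and allyl trans) | COc1cc([C@]2(B3OC(C)(C)C(C)(C)O3)Oc3c(OCc4ccccc4)cc(C4OCCO4)cc3[C@H]2CC=C)ccc1OCc1ccccc1 | intermediate
16 | (2R,3R)-3-allyl-7-benzyloxy-2-(4-benzyloxy-3-methoxyphenyl)-5-(1,3-dioxolan-2-yl)-2,3-dihydro-1-benzofuran | COc1cc([C@@H]2Oc3c(OCc4ccccc4)cc(C4OCCO4)cc3[C@H]2CC=C)ccc1OCc1ccccc1 | intermediate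
17 | (2R,3R)-7-benzyloxy-2-(4-benzyloxy-3-methoxyphenyl)-5-(1,3-dioxolan-2-yl)-3-[(E)-prop-1-enyl]-2,3-dihydro-1-benzofuran | COc1cc([C@@H]2Oc3c(OCc4ccccc4)cc(C4OCCO4)cc3[C@H]2/C=C/C)ccc1OCc1ccccc1 | intermediate
18 | (2R,3R)-7-benzyloxy-2-(4-benzyloxy-3-methoxyphenyl)-5-(1,3-dioxolan-2-yl)-2,3-dihydro-1-benzofuran-3-carbaldehyde | COc1cc([C@@H]2Oc3c(OCc4ccccc4)cc(C4OCCO4)cc3[C@H]2C=O)ccc1OCc1ccccc1 | intermediate (not isolated)
19 | [(2R,3S)-7-benzyloxy-2-(4-benzyloxy-3-methoxyphenyl)-5-(1,3-dioxolan-2-yl)-2,3-dihydro-1-benzofuran-3-yl]methanol | COc1cc([C@@H]2Oc3c(OCc4ccccc4)cc(C4OCCO4)cc3[C@H]2CO)ccc1OCc1ccccc1 | intermediate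
20 | (2R,3S)-7-benzyloxy-2-(4-benzyloxy-3-methoxyphenyl)-3-(hydroxymethyl)-2,3-dihydro-1-benzofuran-5-carbaldehyde | COc1cc([C@@H]2Oc3c(OCc4ccccc4)cc(C=O)cc3[C@H]2CO)ccc1OCc1ccccc1 | intermediate
21 | 2',4',6'-trihydroxyacetophenone (phloroacetophenone) | CC(=O)c1c(O)cc(O)cc1O | starting material
22 | 1-[2,4-bis(benzyloxy)-6-hydroxyphenyl]ethanone | CC(=O)c1c(O)cc(OCc2ccccc2)cc1OCc1ccccc1 | intermediate
23 | (E)-1-[2,4-bis(benzyloxy)-6-hydroxyphenyl]-3-[(2R,3S)-7-benzyloxy-2-(4-benzyloxy-3-methoxyphenyl)-3-(hydroxymethyl)-2,3-dihydro-1-benzofuran-5-yl]prop-2-en-1-one | COc1cc([C@@H]2Oc3c(OCc4ccccc4)cc(/C=C/C(=O)c4c(O)cc(OCc5ccccc5)cc4OCc4ccccc4)cc3[C@H]2CO)ccc1OCc1ccccc1 | intermediate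
24 | 5,7-bis(benzyloxy)-2-[(2R,3S)-7-benzyloxy-2-(4-benzyloxy-3-methoxyphenyl)-3-(hydroxymethyl)-2,3-dihydro-1-benzofuran-5-yl]-3-hydroxy-4H-chromen-4-one | COc1cc([C@@H]2Oc3c(OCc4ccccc4)cc(-c4oc5cc(OCc6ccccc6)cc(OCc6ccccc6)c5c(=O)c4O)cc3[C@H]2CO)ccc1OCc1ccccc1 | intermediate
25 | 2,3-dehydrosilychristin, 3,5,7-trihydroxy-2-[(2R,3S)-7-hydroxy-2-(4-hydroxy-3-methoxyphenyl)-3-(hydroxymethyl)-2,3-dihydro-1-benzofuran-5-yl]-4H-chromen-4-one | COc1cc([C@@H]2Oc3c(O)cc(-c4oc5cc(O)cc(O)c5c(=O)c4O)cc3[C@H]2CO)ccc1O | target

## Step count and risks

Total step count: 16. Longest linear sequence: 13 steps (1 to 25 through steps 1–5, 8–12 and 14–16); steps 6–7 and step 13 prepare the side fragments.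

**Step 8 (key step, new method).**
- **Most likely failure:** the organic groups of 14 may be handed from boron to palladium, so that plain allyl–aryl or allyl–benzofuranyl coupling replaces attack at C3. Attack at C3 may also be slow, because a benzofuran is a weaker π-nucleophile than an indole. Facial selection may be poor, because O1 carries no substituent that helps the ligand tell the faces apart.
- **Fallback (known chemistry, ring D closed at C2–C3 by rhodium carbenoid C–H insertion):** it sets out from 3 and comes back at 19. Mitsunobu etherification of 3 with commercial 4-benzyloxy-3-methoxybenzyl alcohol (PPh3, diisopropyl azodicarboxylate) would give 3-benzyloxy-4-[(4-benzyloxy-3-methoxyphenyl)methoxy]-5-iodobenzaldehyde F1. Acetalisation as in step 5 would give the dioxolane F2. Coupling with the zinc enolate BrZnCH2CO2Me under Pd2(dba)3/P(t-Bu)3 would give the methyl arylacetate F3, and diazo transfer with 4-acetamidobenzenesulfonyl azide and DBU the aryldiazoacetate F4. Insertion into the benzylic C–H bond with Rh2(S-PTTL)4, dirhodium tetrakis[N-phthaloyl-(S)-tert-leucinate], or its enantiomer (whichever sets C2 as R), would give the cis ester F5. NaOMe in MeOH would epimerise C3 to the trans ester F6, and LiAlH4 would reduce F6 to 19.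

**Step 9.**
- **Most likely failure:** loss of configuration at C2, or no reaction. Protonation of the C–B bond relies on benzylic carbanion character, which the electron-rich ring E and the α-oxygen reduce, and a slow reaction leaves time for opening of the C2–O1 bond.
- **Fallback from 15, returning at 16:** oxidation of the C–B bond with NaBO3·4H2O in THF/water would give the hemiketal, which opens to (2R)-2-[3-benzyloxy-5-(1,3-dioxolan-2-yl)-2-hydroxyphenyl]-1-(4-benzyloxy-3-methoxyphenyl)pent-4-en-1-one F7. This is reduced without delay, to limit enolisation at the stereocentre, with NaBH4 to the phenol diol F8 (both carbinol epimers). Camphorsulfonic acid with 4 Å molecular sieves in CH2Cl2 would then ionise the para-alkoxybenzylic alcohol, and the phenol would close ring D trans to the C3 substituent, giving 16.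

**Step 10.**
- **Most likely failure:** the double bond migrates a second time, onto C3, with loss of that stereocentre and aromatisation to a benzofuran as the thermodynamic sink.
- **Fallback from 16, returning at 19, with no isomerisation:** cleavage of the terminal alkene with OsO4 (cat.), NaIO4 and 2,6-lutidine would give the acetaldehyde F9. TBSOTf and Et3N would give the silyl enol ether F10. Ozonolysis of F10 with NaBH4 work-up, as in step 11, would remove the extra carbon and give 19 through 18.

**Step 15.**
- **Most likely failure:** ring closure through the α-carbon to the five-membered aurone, a known tendency of chalcones with a 6'-alkoxy group, or over-oxidation of the electron-rich product.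
- **Fallback from 23, returning at 24:** I2 (catalytic) in DMSO at 120 °C would cyclise and dehydrogenate 23 to the flavone F11. Dimethyldioxirane in acetone/CH2Cl2 followed by a trace of p-toluenesulfonic acid would epoxidise the C2=C3 bond and rearrange the epoxide to the 3-hydroxyflavone 24.

**Step 2.**
- **Most likely failure:** alkylation at the wrong oxygen or at both, because the preference of the dianion for the 3-oxide is only kinetic.
- **Fallback from 2, returning at 7, avoiding the differentiation:** Ac2O and pyridine would give 3,4-diacetoxy-5-iodobenzaldehyde F12. Sonogashira coupling with 4 as in step 3 would give the silylalkyne F13. K2CO3 in MeOH at 60 °C under argon would cleave both acetates and the silyl group and close the furan ring through the only oxygen ortho to the alkyne, giving 7-hydroxy-1-benzofuran-5-carbaldehyde F14. BnBr and K2CO3 in DMF would then give 7.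

## Further compounds

F1 | step 8 | 3-benzyloxy-4-[(4-benzyloxy-3-methoxyphenyl)methoxy]-5-iodobenzaldehyde | COc1cc(COc2c(I)cc(C=O)cc2OCc2ccccc2)ccc1OCc1ccccc1
F2 | step 8 | 2-{3-benzyloxy-4-[(4-benzyloxy-3-methoxyphenyl)methoxy]-5-iodophenyl}-1,3-dioxolane | COc1cc(COc2c(I)cc(C3OCCO3)cc2OCc2ccccc2)ccc1OCc1ccccc1
F3 | step 8 | methyl 2-{3-benzyloxy-2-[(4-benzyloxy-3-methoxyphenyl)methoxy]-5-(1,3-dioxolan-2-yl)phenyl}acetate | COC(=O)Cc1cc(C2OCCO2)cc(OCc2ccccc2)c1OCc1ccc(OCc2ccccc2)c(OC)c1
F4 | step 8 | methyl 2-{3-benzyloxy-2-[(4-benzyloxy-3-methoxyphenyl)methoxy]-5-(1,3-dioxolan-2-yl)phenyl}-2-diazoacetate | COC(=O)C(=[N+]=[N-])c1cc(C2OCCO2)cc(OCc2ccccc2)c1OCc1ccc(OCc2ccccc2)c(OC)c1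
F5 | step 8 | methyl (2R,3S)-7-benzyloxy-2-(4-benzyloxy-3-methoxyphenyl)-5-(1,3-dioxolan-2-yl)-2,3-dihydro-1-benzofuran-3-carboxylate (cis) | COc1cc([C@@H]2Oc3c(OCc4ccccc4)cc(C4OCCO4)cc3[C@@H]2C(=O)OC)ccc1OCc1ccccc1
F6 | step 8 | methyl (2R,3R)-7-benzyloxy-2-(4-benzyloxy-3-methoxyphenyl)-5-(1,3-dioxolan-2-yl)-2,3-dihydro-1-benzofuran-3-carboxylate (trans) | COc1cc([C@@H]2Oc3c(OCc4ccccc4)cc(C4OCCO4)cc3[C@H]2C(=O)OC)ccc1OCc1ccccc1
F7 | step 9 | (2R)-2-[3-benzyloxy-5-(1,3-dioxolan-2-yl)-2-hydroxyphenyl]-1-(4-benzyloxy-3-methoxyphenyl)pent-4-en-1-one | C=CC[C@@H](C(=O)c1ccc(OCc2ccccc2)c(OC)c1)c1cc(C2OCCO2)cc(OCc2ccccc2)c1O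
F8 | step 9 | (2R)-2-[3-benzyloxy-5-(1,3-dioxolan-2-yl)-2-hydroxyphenyl]-1-(4-benzyloxy-3-methoxyphenyl)pent-4-en-1-ol, both C1 epimers | C=CC[C@@H](C(O)c1ccc(OCc2ccccc2)c(OC)c1)c1cc(C2OCCO2)cc(OCc2ccccc2)c1O
F9 | step 10 | 2-[(2R,3R)-7-benzyloxy-2-(4-benzyloxy-3-methoxyphenyl)-5-(1,3-dioxolan-2-yl)-2,3-dihydro-1-benzofuran-3-yl]acetaldehyde | COc1cc([C@@H]2Oc3c(OCc4ccccc4)cc(C4OCCO4)cc3[C@H]2CC=O)ccc1OCc1ccccc1
F10 | step 10 | (2R,3R)-7-benzyloxy-2-(4-benzyloxy-3-methoxyphenyl)-3-[2-(tert-butyldimethylsilyloxy)ethenyl]-5-(1,3-dioxolan-2-yl)-2,3-dihydro-1-benzofuran, E/Z mixture | COc1cc([C@@H]2Oc3c(OCc4ccccc4)cc(C4OCCO4)cc3[C@H]2C=CO[Si](C)(C)C(C)(C)C)ccc1OCc1ccccc1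
F11 | step 15 | 5,7-bis(benzyloxy)-2-[(2R,3S)-7-benzyloxy-2-(4-benzyloxy-3-methoxyphenyl)-3-(hydroxymethyl)-2,3-dihydro-1-benzofuran-5-yl]-4H-chromen-4-one | COc1cc([C@@H]2Oc3c(OCc4ccccc4)cc(-c4cc(=O)c5c(OCc6ccccc6)cc(OCc6ccccc6)cc5o4)cc3[C@H]2CO)ccc1OCc1ccccc1
F12 | step 2 | 3,4-diacetoxy-5-iodobenzaldehyde | CC(=O)Oc1cc(C=O)cc(I)c1OC(C)=O
F13 | step 2 | 3,4-diacetoxy-5-[(trimethylsilyl)ethynyl]benzaldehyde | CC(=O)Oc1cc(C=O)cc(C#C[Si](C)(C)C)c1OC(C)=O
F14 | step 2 | 7-hydroxy-1-benzofuran-5-carbaldehyde | O=Cc1cc(O)c2occc2c1
A1 | alternative 1 | 3-benzyloxy-2-[(2R,3S)-7-benzyloxy-2-(4-benzyloxy-3-methoxyphenyl)-3-(tert-butyldimethylsilyloxymethyl)-2,3-dihydro-1-benzofuran-5-yl]-5-hydroxy-7-(triisopropylsilyloxy)-4H-chromen-4-one | COc1cc([C@@H]2Oc3c(OCc4ccccc4)cc(-c4oc5cc(O[Si](C(C)C)(C(C)C)C(C)C)cc(O)c5c(=O)c4OCc4ccccc4)cc3[C@H]2CO[Si](C)(C)C(C)(C)C)ccc1OCc1ccccc1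
A2 | alternative 1 | 3-benzyloxy-2-[(2R,3S)-7-benzyloxy-2-(4-benzyloxy-3-methoxyphenyl)-3-(tert-butyldimethylsilyloxymethyl)-2,3-dihydro-1-benzofuran-5-yl]-6-(2-diazoacetyl)-4H-pyran-4-one | COc1cc([C@@H]2Oc3c(OCc4ccccc4)cc(-c4oc(C(=O)C=[N+]=[N-])cc(=O)c4OCc4ccccc4)cc3[C@H]2CO[Si](C)(C)C(C)(C)C)ccc1OCc1ccccc1
A3 | alternative 1 | (triisopropylsilyloxy)ethyne | C#CO[Si](C(C)C)(C(C)C)C(C)C
A4 | alternative 2 | methyl (2R,3R)-7-benzyloxy-2-(4-benzyloxy-3-methoxyphenyl)-5-bromo-2,3-dihydro-1-benzofuran-3-carboxylate (trans) | COc1cc([C@@H]2Oc3c(OCc4ccccc4)cc(Br)cc3[C@H]2C(=O)OC)ccc1OCc1ccccc1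
A5 | alternative 2 | methyl 2-{3-benzyloxy-2-[(4-benzyloxy-3-methoxyphenyl)methoxy]-5-bromophenyl}-2-diazoacetate | COC(=O)C(=[N+]=[N-])c1cc(Br)cc(OCc2ccccc2)c1OCc1ccc(OCc2ccccc2)c(OC)c1
A6 | alternative 3 | (2R,3S)-7-benzyloxy-2-(4-benzyloxy-3-methoxyphenyl)-5-bromo-3-(tert-butyldimethylsilyloxymethyl)-2,3-dihydro-1-benzofuran (trans) | COc1cc([C@@H]2Oc3c(OCc4ccccc4)cc(Br)cc3[C@H]2CO[Si](C)(C)C(C)(C)C)ccc1OCc1ccccc1
A7 | alternative 3 | 2-benzyloxy-4-bromo-6-[2-(tert-butyldimethylsilyloxy)-1-(4-methylbenzenesulfonyl)ethyl]phenol (racemic) | Cc1ccc(S(=O)(=O)C(CO[Si](C)(C)C(C)(C)C)c2cc(Br)cc(OCc3ccccc3)c2O)cc1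
A8 | alternative 3 | (2R,5R)-1-(4-benzyloxy-3-methoxybenzyl)-2,5-dimethylthiolan-1-ium trifluoromethanesulfonate (or its enantiomer) | COc1cc(C[S+]2[C@H](C)CC[C@H]2C)ccc1OCc1ccccc1.[O-]S(=O)(=O)C(F)(F)F
A9 | alternative 3 | 2-benzyloxy-4-bromo-6-[2-(tert-butyldimethylsilyloxy)ethylidene]cyclohexa-2,4-dien-1-one | O=C1C(OCc2ccccc2)=CC(Br)=CC1=CCO[Si](C)(C)C(C)(C)C
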